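1.55 is the number I carry through these flasks: the rate constant times the coupling partner's charge to the power 3/2 times the time, the Damköhler number, which I call N. It counts how many charges of substrate the run turns over at its opening pace.

| flask | substrate | coupling partner | remark | time |
|---|---|---|---|---|
| dusk | 0.050 M | 0.0550 M | one stirred flow tank at steady state, fed with the mixture as stated, mean residence time 30 h |  |
| winter | 0.050 M | 0.0550 M | everything together in a closed stirred flask, run for 30 h | 30 h |
| midnight | 0.050 M | 0.0550 M (fed, over 24.0 h) | all but coupling partner at the start; coupling partner goes in evenly over 24.0 h, the run ends at 30 h | 30 h |
| dawn | 0.050 M (fed, over 24.0 h) | 0.0550 M | all but substrate at the start; substrate goes in evenly over 24.0 h, the run ends at 30 h | 30 h |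

* the set-up with the highest amount of target at the outlet or at the end, in percent of the substrate put in ("none" if the first two lie within 2 percentage points) (dusk / winter / midnight / dawn / none)
* amount of target at the outlet or at the end, in percent of the substrate put in, dusk
* amount of target at the outlet or at the end, in percent of the substrate put in, winter
* amount of target at the outlet or at the end, in percent of the substrate put in, midnight
* amount of target at the outlet or at the end, in percent of the substrate put in, dawn

- the stated concentrations are those of everything mixed, before any reaction; amounts are the same in each set-up
- the feed brings no volume worth counting
- run time (winter): 30 h

The rate is first order in substrate and of order 3/2 in coupling partner. Their charges stand at a ratio of 1.10, so I let one fraction left, f, serve for both, and the rate goes as f to the power 5/2. Integrated, f to the power −3/2 climbs in a straight line from 1, by 3/2 of N. For winter that gives 55.1 %.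

The dusk tank sits at its outlet fraction, so the part converted equals N times f to the power 5/2; guessing f at 0.600 gives 43.2 %.

A dose fed evenly has on average half the dosing time less to react, so I shorten the clock to N = 0.929. That gives 44.1 % for midnight and 44.1 % for dawn. My pick is winter. One number was not enough: the dosed flasks also needed the dosing time, and my reckoning cannot part midnight from dawn.

The forecast gives 42.6 % for dusk, 57 % for winter, 41 % for midnight and 44 % for dawn, and names winter: “the closed flask wins by keeping both concentrations high from the start”. Its winter stands higher than mine, and it does part the dosed flasks.

The simulation gives 42.6 % for dusk, 57.0 % for winter, 41.1 % for midnight and 44.0 % for dawn, so the best is winter.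

    substrate + coupling partner → target, rate k1*[substrate]*[coupling partner]^1.5 (k1 = 4.0 M⁻¹·⁵ h⁻¹)

Winter's shortfall from full conversion comes in part from the wearing away of coupling partner, acting together with the length of the run: holding coupling partner at its charge gives 78.7 %, and a run ten times as long gives 92.2 %. The held case is pseudo-first-order, with substrate's fraction left equal to exp(−N), so N gives 78.8 %. For winter read at 12 h, N is 0.619, and the closed form gives 35.5 %; the computed reading is 36.3 %.

The constants are made up; the run is a simulation.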